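**Retrosynthetic overview**

- The target comes from a hepta-allyl precursor: the last step removes four aryl allyl ethers and three allyl esters under neutral palladium catalysis.
- The ester C–O bond is cut between the conjugated C3 carboxyl of the dihydronaphthalene and the hydroxyl of diallyl (S)-malate (from L-malic acid); the C2 carboxyl is kept apart as an allyl ester.
- Ring B is the only ring formed (rings A and C are both bought as 3,4-dihydroxybenzaldehyde). It closes last in the skeleton, by intramolecular Friedel–Crafts attack of ring A on a benzylic cation (C1–C8a), trans to the C2 substituent.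
- The key C1–C2 bond comes from an intermolecular Evans boron aldol between a benzylidenesuccinyl imide of (R)-4-benzyl-2-oxazolidinone and 3,4-bis(allyloxy)benzaldehyde; this sets C2.
- The C3=C4 bond comes from a Stobbe condensation of the same aldehyde with di-tert-butyl succinate, which also differentiates the two carboxyls.

Assumption: lignan numbering is used for the dihydronaphthalene (C1 bears the pendant aryl, C2 the saturated carboxyl, C3 the conjugated carboxyl, C4 is the vinylic CH); read this way the target is the trans-(1R,2S) acid whose C3 carboxyl is esterified by the hydroxyl of (S)-malic acid.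

**Route**

Step 1
Reactants: 1 3,4-dihydroxybenzaldehyde
Product: 2 3,4-bis(allyloxy)benzaldehyde
Conditions: allyl bromide (2.5 equiv), K2CO3, DMF, 60 °C
Reagents that add atoms: allyl bromide, C=CCBr
Why: Williamson ether synthesis: both phenoxides are alkylated by the allylic bromide while the aldehyde is untouched, and allyl is chosen because it survives base, TFA and peroxide and leaves at the end under neutral palladium catalysis.

Step 2
Reactants: 2 3,4-bis(allyloxy)benzaldehyde, 3 di-tert-butyl succinate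
Product: 5 (E)-4-[3,4-bis(allyloxy)phenyl]-3-(tert-butoxycarbonyl)but-3-enoic acid, via paraconate lactone 4 (not isolated)
Conditions: KOt-Bu, t-BuOH, 60 °C; then aq. HCl
Reagents that add atoms: none
Why: Stobbe condensation: the succinate enolate adds to the aldehyde (aldol), the alkoxide lactonises to 4 and E1cB opening gives the E-benzylidene half-ester (aryl cis to CH2CO2H, as ring closure later needs) with the conjugated carboxyl as tert-butyl ester and the saturated one free; no stereocenter is formed.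

Step 3
Reactants: 5 (E)-4-[3,4-bis(allyloxy)phenyl]-3-(tert-butoxycarbonyl)but-3-enoic acid, 6 (R)-4-benzyl-2-oxazolidinone
Product: 8 tert-butyl (E)-2-[3,4-bis(allyloxy)benzylidene]-4-[(R)-4-benzyl-2-oxooxazolidin-3-yl]-4-oxobutanoate, via mixed pivalic anhydride 7 (not isolated)
Conditions: PivCl, Et3N, THF, −20 °C; then 6, LiCl, −20 °C → rt
Reagents that add atoms: none
Why: Mixed-anhydride N-acylation: the oxazolidinone, activated by LiCl/Et3N, attacks the unhindered carbonyl of 7 and not the pivaloyl one, placing the auxiliary on the saturated carboxyl without touching the alkene geometry.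

Step 4
Reactants: 8 tert-butyl (E)-2-[3,4-bis(allyloxy)benzylidene]-4-[(R)-4-benzyl-2-oxooxazolidin-3-yl]-4-oxobutanoate, 2 3,4-bis(allyloxy)benzaldehyde
Product: 10 (R)-4-benzyl-3-[(2R,3E)-4-[3,4-bis(allyloxy)phenyl]-2-{(R)-[3,4-bis(allyloxy)phenyl](hydroxy)methyl}-3-(tert-butoxycarbonyl)but-3-enoyl]oxazolidin-2-one, via dibutylboron Z-enolate 9 (not isolated)
Conditions: Bu2BOTf, i-Pr2NEt, CH2Cl2, −78 → 0 °C; then 2, −78 → 0 °C; then pH 7 buffer, MeOH, H2O2, 0 °C
Reagents that add atoms: none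
Why: Evans syn aldol (the key intermolecular C1–C2 bond formation): the Z boron dienolate reacts at its α-carbon through a Zimmerman–Traxler chair on the face away from the benzyl group of the (R)-auxiliary, setting the α-carbon R (this becomes C2 S of the target once C1 is a diarylmethine) and the carbinol R, which is erased in the next step.

Step 5
Reactants: 10 (R)-4-benzyl-3-[(2R,3E)-4-[3,4-bis(allyloxy)phenyl]-2-{(R)-[3,4-bis(allyloxy)phenyl](hydroxy)methyl}-3-(tert-butoxycarbonyl)but-3-enoyl]oxazolidin-2-one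
Product: 12 (1R,2S)-6,7-bis(allyloxy)-1-[3,4-bis(allyloxy)phenyl]-2-{[(R)-4-benzyl-2-oxooxazolidin-3-yl]carbonyl}-1,2-dihydronaphthalene-3-carboxylic acid, via cyclised tert-butyl ester 11 (not isolated)
Conditions: TFA/CH2Cl2 (1:4), 0 °C → rt
Reagents that add atoms: none
Why: Intramolecular Friedel–Crafts alkylation: TFA ionises the carbinol to a para-alkoxybenzyl cation that ring A attacks para to its 3-allyloxy group (six-membered ring B), the aryl group ending trans to the C2 imide so that C1 is set R under control of C2, and the same acid then cleaves the tert-butyl ester to unveil the C3 acid.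

Step 6
Reactants: 12 (1R,2S)-6,7-bis(allyloxy)-1-[3,4-bis(allyloxy)phenyl]-2-{[(R)-4-benzyl-2-oxooxazolidin-3-yl]carbonyl}-1,2-dihydronaphthalene-3-carboxylic acid
Product: 13 4-methoxybenzyl (1R,2S)-6,7-bis(allyloxy)-1-[3,4-bis(allyloxy)phenyl]-2-{[(R)-4-benzyl-2-oxooxazolidin-3-yl]carbonyl}-1,2-dihydronaphthalene-3-carboxylate
Conditions: PMBCl, KHCO3, NaI (cat.), DMF, rt
Reagents that add atoms: 4-methoxybenzyl chloride, COc1ccc(CCl)cc1
Why: Carboxylate O-alkylation (SN2) under nearly neutral conditions masks the C3 acid as an ester that resists LiOOH and is later removed by dilute acid without touching allyl groups; KHCO3 is too weak to epimerise C2.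

Step 7
Reactants: 13 4-methoxybenzyl (1R,2S)-6,7-bis(allyloxy)-1-[3,4-bis(allyloxy)phenyl]-2-{[(R)-4-benzyl-2-oxooxazolidin-3-yl]carbonyl}-1,2-dihydronaphthalene-3-carboxylate
Product: 15 (1R,2S)-6,7-bis(allyloxy)-1-[3,4-bis(allyloxy)phenyl]-3-[(4-methoxybenzyloxy)carbonyl]-1,2-dihydronaphthalene-2-carboxylic acid, via peroxy acid 14 (not isolated)
Conditions: LiOH, H2O2, THF/H2O (3:1), 0 °C; then Na2SO3; then aq. HCl to pH 3
Reagents that add atoms: hydrogen peroxide (acting as LiOOH), OO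
Why: Evans auxiliary cleavage: hydroperoxide attacks the exocyclic imide carbonyl selectively even when it is hindered, sulfite reduces the peroxy acid 14, and the conjugated PMB ester and the C2 stereocenter are untouched at 0 °C.

Step 8
Reactants: 15 (1R,2S)-6,7-bis(allyloxy)-1-[3,4-bis(allyloxy)phenyl]-3-[(4-methoxybenzyloxy)carbonyl]-1,2-dihydronaphthalene-2-carboxylic acid
Product: 16 2-allyl 3-(4-methoxybenzyl) (1R,2S)-6,7-bis(allyloxy)-1-[3,4-bis(allyloxy)phenyl]-1,2-dihydronaphthalene-2,3-dicarboxylate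
Conditions: allyl bromide, KHCO3, DMF, rt
Reagents that add atoms: allyl bromide, C=CCBr
Why: Carboxylate O-alkylation (SN2) with a base too weak to epimerise C2 gives the allyl ester that will leave with the other allyl groups in the last step.

Step 9
Reactants: 16 2-allyl 3-(4-methoxybenzyl) (1R,2S)-6,7-bis(allyloxy)-1-[3,4-bis(allyloxy)phenyl]-1,2-dihydronaphthalene-2,3-dicarboxylate
Product: 17 (1R,2S)-2-(allyloxycarbonyl)-6,7-bis(allyloxy)-1-[3,4-bis(allyloxy)phenyl]-1,2-dihydronaphthalene-3-carboxylic acid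
Conditions: TFA (10 vol %), anisole, CH2Cl2, 0 °C
Reagents that add atoms: none
Why: Acidolysis of the PMB ester (SN1, the 4-methoxybenzyl cation is trapped by anisole) frees only the conjugated C3 acid, since allyl esters and aryl allyl ethers are inert to dilute TFA.

Step 10
Reactants: 18 (S)-malic acid (L-malic acid)
Product: 19 diallyl (S)-malate
Conditions: allyl alcohol (excess), TsOH·H2O (cat.), toluene, reflux, Dean–Stark
Reagents that add atoms: allyl alcohol, C=CCO
Why: Fischer esterification with azeotropic removal of water esterifies both carboxyls while the secondary hydroxyl and the S stereocenter (chiral pool) are unaffected.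

Step 11
Reactants: 17 (1R,2S)-2-(allyloxycarbonyl)-6,7-bis(allyloxy)-1-[3,4-bis(allyloxy)phenyl]-1,2-dihydronaphthalene-3-carboxylic acid, 19 diallyl (S)-malate
Product: 20 diallyl (S)-2-{[(1R,2S)-2-(allyloxycarbonyl)-6,7-bis(allyloxy)-1-[3,4-bis(allyloxy)phenyl]-1,2-dihydronaphthalen-3-yl]carbonyloxy}succinate
Conditions: DIC, DMAP (0.2 equiv), CH2Cl2, 0 °C → rt
Reagents that add atoms: none
Why: Steglich esterification: the carbodiimide-activated C3 acid acylates the malate hydroxyl without breaking the C–O bond at the malate carbon, so S is retained, and the C3 acyl carbon has no α-hydrogen through which a ketene could form.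

Step 12
Reactants: 20 diallyl (S)-2-{[(1R,2S)-2-(allyloxycarbonyl)-6,7-bis(allyloxy)-1-[3,4-bis(allyloxy)phenyl]-1,2-dihydronaphthalen-3-yl]carbonyloxy}succinate
Product: 21 (S)-2-{[(1R,2S)-2-carboxy-6,7-dihydroxy-1-(3,4-dihydroxyphenyl)-1,2-dihydronaphthalen-3-yl]carbonyloxy}succinic acid (CNP0323723.1)
Conditions: Pd(PPh3)4 (10 mol %), morpholine (20 equiv), THF, rt, under argon; then aq. HCl
Reagents that add atoms: none
Why: Tsuji–Trost deallylation: zerovalent palladium ionises all four aryl allyl ethers and three allyl esters to π-allyl complexes that morpholine traps, which leaves the enoate double bond, the malate ester linkage and all three stereocenters untouched.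

**Compound list**

1 | 3,4-dihydroxybenzaldehyde | O=Cc1ccc(O)c(O)c1 | starting material
2 | 3,4-bis(allyloxy)benzaldehyde | O=Cc1ccc(OCC=C)c(OCC=C)c1 | intermediate
3 | di-tert-butyl succinate | CC(C)(C)OC(=O)CCC(=O)OC(C)(C)C | starting material
4 | tert-butyl 2-[3,4-bis(allyloxy)phenyl]-5-oxotetrahydrofuran-3-carboxylate (paraconate lactone, racemic cis/trans mixture, not isolated) | O=C1CC(C(=O)OC(C)(C)C)C(c2ccc(OCC=C)c(OCC=C)c2)O1 | intermediate
5 | (E)-4-[3,4-bis(allyloxy)phenyl]-3-(tert-butoxycarbonyl)but-3-enoic acid | OC(=O)C/C(=C\c1ccc(OCC=C)c(OCC=C)c1)C(=O)OC(C)(C)C | intermediate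
6 | (R)-4-benzyl-2-oxazolidinone | O=C1OC[C@@H](Cc2ccccc2)N1 | starting material
7 | (E)-4-[3,4-bis(allyloxy)phenyl]-3-(tert-butoxycarbonyl)but-3-enoic pivalic anhydride (not isolated) | CC(C)(C)C(=O)OC(=O)C/C(=C\c1ccc(OCC=C)c(OCC=C)c1)C(=O)OC(C)(C)C | intermediate
8 | tert-butyl (E)-2-[3,4-bis(allyloxy)benzylidene]-4-[(R)-4-benzyl-2-oxooxazolidin-3-yl]-4-oxobutanoate | O=C(C/C(=C\c1ccc(OCC=C)c(OCC=C)c1)C(=O)OC(C)(C)C)N1C(=O)OC[C@H]1Cc1ccccc1 | intermediate
9 | dibutylboron Z(O)-enolate of 8 (not isolated) | CCCCB(CCCC)O/C(=C\C(C(=O)OC(C)(C)C)=C/c1ccc(OCC=C)c(OCC=C)c1)N1C(=O)OC[C@H]1Cc1ccccc1 | intermediate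
10 | (R)-4-benzyl-3-[(2R,3E)-4-[3,4-bis(allyloxy)phenyl]-2-{(R)-[3,4-bis(allyloxy)phenyl](hydroxy)methyl}-3-(tert-butoxycarbonyl)but-3-enoyl]oxazolidin-2-one | O=C([C@@H]([C@@H](O)c1ccc(OCC=C)c(OCC=C)c1)/C(=C\c1ccc(OCC=C)c(OCC=C)c1)C(=O)OC(C)(C)C)N1C(=O)OC[C@H]1Cc1ccccc1 | intermediate
11 | tert-butyl (1R,2S)-6,7-bis(allyloxy)-1-[3,4-bis(allyloxy)phenyl]-2-{[(R)-4-benzyl-2-oxooxazolidin-3-yl]carbonyl}-1,2-dihydronaphthalene-3-carboxylate (not isolated) | CC(C)(C)OC(=O)C1=Cc2cc(OCC=C)c(OCC=C)cc2[C@@H](c2ccc(OCC=C)c(OCC=C)c2)[C@@H]1C(=O)N1C(=O)OC[C@H]1Cc1ccccc1 | intermediate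
12 | (1R,2S)-6,7-bis(allyloxy)-1-[3,4-bis(allyloxy)phenyl]-2-{[(R)-4-benzyl-2-oxooxazolidin-3-yl]carbonyl}-1,2-dihydronaphthalene-3-carboxylic acid | OC(=O)C1=Cc2cc(OCC=C)c(OCC=C)cc2[C@@H](c2ccc(OCC=C)c(OCC=C)c2)[C@@H]1C(=O)N1C(=O)OC[C@H]1Cc1ccccc1 | intermediate
13 | 4-methoxybenzyl (1R,2S)-6,7-bis(allyloxy)-1-[3,4-bis(allyloxy)phenyl]-2-{[(R)-4-benzyl-2-oxooxazolidin-3-yl]carbonyl}-1,2-dihydronaphthalene-3-carboxylate | COc1ccc(COC(=O)C2=Cc3cc(OCC=C)c(OCC=C)cc3[C@@H](c3ccc(OCC=C)c(OCC=C)c3)[C@@H]2C(=O)N2C(=O)OC[C@H]2Cc2ccccc2)cc1 | intermediate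
14 | (1R,2S)-6,7-bis(allyloxy)-1-[3,4-bis(allyloxy)phenyl]-3-[(4-methoxybenzyloxy)carbonyl]-1,2-dihydronaphthalene-2-carboperoxoic acid (not isolated) | COc1ccc(COC(=O)C2=Cc3cc(OCC=C)c(OCC=C)cc3[C@@H](c3ccc(OCC=C)c(OCC=C)c3)[C@@H]2C(=O)OO)cc1 | intermediate
15 | (1R,2S)-6,7-bis(allyloxy)-1-[3,4-bis(allyloxy)phenyl]-3-[(4-methoxybenzyloxy)carbonyl]-1,2-dihydronaphthalene-2-carboxylic acid | COc1ccc(COC(=O)C2=Cc3cc(OCC=C)c(OCC=C)cc3[C@@H](c3ccc(OCC=C)c(OCC=C)c3)[C@@H]2C(=O)O)cc1 | intermediate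
16 | 2-allyl 3-(4-methoxybenzyl) (1R,2S)-6,7-bis(allyloxy)-1-[3,4-bis(allyloxy)phenyl]-1,2-dihydronaphthalene-2,3-dicarboxylate | COc1ccc(COC(=O)C2=Cc3cc(OCC=C)c(OCC=C)cc3[C@@H](c3ccc(OCC=C)c(OCC=C)c3)[C@@H]2C(=O)OCC=C)cc1 | intermediate
17 | (1R,2S)-2-(allyloxycarbonyl)-6,7-bis(allyloxy)-1-[3,4-bis(allyloxy)phenyl]-1,2-dihydronaphthalene-3-carboxylic acid | OC(=O)C1=Cc2cc(OCC=C)c(OCC=C)cc2[C@@H](c2ccc(OCC=C)c(OCC=C)c2)[C@@H]1C(=O)OCC=C | intermediate
18 | (S)-malic acid (L-malic acid) | OC(=O)C[C@H](O)C(=O)O | starting material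
19 | diallyl (S)-malate | C=CCOC(=O)C[C@H](O)C(=O)OCC=C | intermediate
20 | diallyl (S)-2-{[(1R,2S)-2-(allyloxycarbonyl)-6,7-bis(allyloxy)-1-[3,4-bis(allyloxy)phenyl]-1,2-dihydronaphthalen-3-yl]carbonyloxy}succinate | C=CCOC(=O)C[C@H](OC(=O)C1=Cc2cc(OCC=C)c(OCC=C)cc2[C@@H](c2ccc(OCC=C)c(OCC=C)c2)[C@@H]1C(=O)OCC=C)C(=O)OCC=C | intermediate
21 | (S)-2-{[(1R,2S)-2-carboxy-6,7-dihydroxy-1-(3,4-dihydroxyphenyl)-1,2-dihydronaphthalen-3-yl]carbonyloxy}succinic acid (CNP0323723.1) | O=C(O)C[C@H](OC(=O)C1=Cc2cc(O)c(O)cc2[C@@H](c2ccc(O)c(O)c2)[C@@H]1C(=O)O)C(=O)O | target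

**Step count and risks**

Total step count: 12. Longest linear sequence: 11 steps (1 → 2 → 5 → 8 → 10 → 12 → 13 → 15 → 16 → 17 → 20 → 21); step 10 is the only side branch.

The three steps most likely to fail:

Step 4 (Evans aldol). The boron dienolate carries a bulky α-alkenyl group and the aldehyde is electron-rich, so conversion may be low or attack may occur at the γ-carbon. The fallback gives up auxiliary control and resolves through the malate ester. It sets out from 5:
- Allyl bromide/KHCO3 in DMF gives 4-allyl 1-tert-butyl (E)-2-[3,4-bis(allyloxy)benzylidene]succinate F1.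
- Deprotonation with LiN(i-Pr)2 in THF at −78 °C and addition of aldehyde 2 (quench with AcOH at −78 °C) gives 4-allyl 1-tert-butyl (E)-2-[3,4-bis(allyloxy)benzylidene]-3-{[3,4-bis(allyloxy)phenyl](hydroxy)methyl}succinate F2 as a racemic diastereomer mixture.
- TFA/CH2Cl2 closes ring B trans and cleaves the tert-butyl ester, giving 17 together with its enantiomer (1S,2R)-2-(allyloxycarbonyl)-6,7-bis(allyloxy)-1-[3,4-bis(allyloxy)phenyl]-1,2-dihydronaphthalene-3-carboxylic acid F3.
- Esterification of this racemate with 19 as in step 11 gives 20 and its diastereomer diallyl (S)-2-{[(1S,2R)-2-(allyloxycarbonyl)-6,7-bis(allyloxy)-1-[3,4-bis(allyloxy)phenyl]-1,2-dihydronaphthalen-3-yl]carbonyloxy}succinate F4, which are separated by preparative HPLC.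
- The route is rejoined at 20.

Step 5 (Friedel–Crafts closure on the imide). The cation may be intercepted by the oxazolidinone carbonyl, may persist as a γ-lactone with the C3 carboxyl, or may eliminate to the bis-benzylidene diene. The fallback removes the auxiliary before ring closure, so the cyclisation substrate is a simple ester. It sets out from 10:
- LiOH/H2O2 in THF/H2O at 0 °C gives (2R,3E)-4-[3,4-bis(allyloxy)phenyl]-2-{(R)-[3,4-bis(allyloxy)phenyl](hydroxy)methyl}-3-(tert-butoxycarbonyl)but-3-enoic acid F5.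
- Allyl bromide/KHCO3 in DMF gives 4-allyl 1-tert-butyl (2E,3R)-2-[3,4-bis(allyloxy)benzylidene]-3-{(R)-[3,4-bis(allyloxy)phenyl](hydroxy)methyl}succinate F6.
- TFA/CH2Cl2 then closes ring B trans to the C2 ester and cleaves the tert-butyl ester in the same operation.
- The route is rejoined at 17, so the PMB detour of steps 6 to 9 is not needed.

Step 11 (Steglich esterification). A hindered conjugated acid meets a poorly nucleophilic secondary α-hydroxy ester, so N-acylurea formation or DMAP-induced epimerisation at C2 may win. The fallback activates the alcohol instead of the acid. It sets out from 17: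
- Bought D-malic acid is esterified with allyl alcohol exactly as in step 10 to give diallyl (R)-malate F7.
- Mitsunobu coupling of 17 with F7 (PPh3, DIAD, THF, 0 °C → rt) lets the carboxylate displace the activated hydroxyl with inversion, which gives the (S)-malate ester.
- The route is rejoined at 20.

**Further compounds**

F1 | step 4 | 4-allyl 1-tert-butyl (E)-2-[3,4-bis(allyloxy)benzylidene]succinate | C=CCOC(=O)C/C(=C\c1ccc(OCC=C)c(OCC=C)c1)C(=O)OC(C)(C)C
F2 | step 4 | 4-allyl 1-tert-butyl (E)-2-[3,4-bis(allyloxy)benzylidene]-3-{[3,4-bis(allyloxy)phenyl](hydroxy)methyl}succinate (racemic diastereomer mixture) | C=CCOC(=O)C(C(O)c1ccc(OCC=C)c(OCC=C)c1)/C(=C\c1ccc(OCC=C)c(OCC=C)c1)C(=O)OC(C)(C)C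
F3 | step 4 | (1S,2R)-2-(allyloxycarbonyl)-6,7-bis(allyloxy)-1-[3,4-bis(allyloxy)phenyl]-1,2-dihydronaphthalene-3-carboxylic acid | OC(=O)C1=Cc2cc(OCC=C)c(OCC=C)cc2[C@H](c2ccc(OCC=C)c(OCC=C)c2)[C@H]1C(=O)OCC=C
F4 | step 4 | diallyl (S)-2-{[(1S,2R)-2-(allyloxycarbonyl)-6,7-bis(allyloxy)-1-[3,4-bis(allyloxy)phenyl]-1,2-dihydronaphthalen-3-yl]carbonyloxy}succinate | C=CCOC(=O)C[C@H](OC(=O)C1=Cc2cc(OCC=C)c(OCC=C)cc2[C@H](c2ccc(OCC=C)c(OCC=C)c2)[C@H]1C(=O)OCC=C)C(=O)OCC=C
F5 | step 5 | (2R,3E)-4-[3,4-bis(allyloxy)phenyl]-2-{(R)-[3,4-bis(allyloxy)phenyl](hydroxy)methyl}-3-(tert-butoxycarbonyl)but-3-enoic acid | OC(=O)[C@@H]([C@@H](O)c1ccc(OCC=C)c(OCC=C)c1)/C(=C\c1ccc(OCC=C)c(OCC=C)c1)C(=O)OC(C)(C)C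
F6 | step 5 | 4-allyl 1-tert-butyl (2E,3R)-2-[3,4-bis(allyloxy)benzylidene]-3-{(R)-[3,4-bis(allyloxy)phenyl](hydroxy)methyl}succinate | C=CCOC(=O)[C@@H]([C@@H](O)c1ccc(OCC=C)c(OCC=C)c1)/C(=C\c1ccc(OCC=C)c(OCC=C)c1)C(=O)OC(C)(C)C
F7 | step 11 | diallyl (R)-malate | C=CCOC(=O)C[C@@H](O)C(=O)OCC=C
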